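**Strategy**

The synthesis rests on disconnecting the O1–C2 bond of the dihydrofuran ring (O1, C2, C3, C3a, C7a). The C3 stereocentre with its 3,5-dioxygenated aryl group and the 5,6-substitution of ring A are exactly those of a 4-aryl-6-chloro-7-methoxy-dihydrocoumarin, which asymmetric conjugate addition makes reliably. In one operation hydroxide opens the trans 3-bromo lactone 9 and the phenoxide so released attacks the bromide-bearing carbon with inversion, contracting the six-membered lactone to the trans 2,3-dihydrobenzofuran-2-carboxylic acid 11. The carboxyl group then becomes the radical handle for the catechol ring at C2, the chloride the Heck handle for the stilbene, and seven methyl ethers fall in the last step.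

Key step: step 5

Remark (stereochemistry): the target is the trans (2S,3S) isomer; the ring closure inverts the bromide-bearing carbon, so the trans (3R,4S) bromolactone 9 is the matching precursor. (S)-SEGPHOS is assumed to give the (S)-lactone 7 by analogy with the established sense of induction for coumarins; the antipodal ligand is taken if the first run shows the opposite sense.

Remark (spectator groups): chlorine is kept as the dormant stilbene handle because it is inert to monovalent rhodium, the enolate, hydroxide and the nickel/iridium coupling of an aryl iodide, yet Pd/P(t-Bu)3 engages it. The C2 configuration made in step 5 is transient: step 6 passes through a planar C2 radical and sets it again anti to the C3 aryl group.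

**Route**

Step 1
Reactants: 1 4-chlororesorcinol; 2 malic acid (racemic)
Product: 4 6-chloro-7-hydroxy-2H-chromen-2-one, via formylacetic acid 3 (not isolated)
Conditions: conc. H2SO4, 100–110 °C, 2 h; pour onto ice
Reagents that add atoms: none
Why: von Pechmann condensation, in which malic acid loses CO and water in hot sulfuric acid to give formylacetic acid 3, which alkylates the resorcinol at C6 (para to one hydroxyl, ortho to the other, C4 being blocked by chlorine) and lactonises to the coumarin.

Step 2
Reactants: 4 6-chloro-7-hydroxy-2H-chromen-2-one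
Product: 5 6-chloro-7-methoxy-2H-chromen-2-one
Conditions: MeI (1.5 equiv), K2CO3 (2 equiv), acetone, reflux
Reagents that add atoms: iodomethane, CI
Why: Williamson ether synthesis, the acidic 7-hydroxyl being deprotonated by carbonate and methylated by SN2 on iodomethane while the lactone is stable to these anhydrous, weakly basic conditions.

Step 3
Reactants: 5 6-chloro-7-methoxy-2H-chromen-2-one; 6 3,5-dimethoxyphenylboronic acid
Product: 7 (S)-6-chloro-4-(3,5-dimethoxyphenyl)-7-methoxychroman-2-one
Conditions: Rh(acac)(C2H4)2 (3 mol%), (S)-SEGPHOS (3.3 mol%), 6 (5 equiv, in portions), dioxane/H2O 10:1, 60 °C; 1 M HCl work-up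
Reagents that add atoms: none
Why: Hayashi–Miyaura asymmetric 1,4-addition, in which an aryl–rhodium species of monovalent rhodium adds across C3=C4 inside the chiral pocket of the bisphosphine and water protonates the resulting rhodium enolate, so the C4 stereocentre is set as S by catalyst control while the aryl chloride stays inert.

Step 4
Reactants: 7 (S)-6-chloro-4-(3,5-dimethoxyphenyl)-7-methoxychroman-2-one
Product: 9 (3R,4S)-3-bromo-6-chloro-4-(3,5-dimethoxyphenyl)-7-methoxychroman-2-one, via lithium enolate 8 (not isolated)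
Conditions: LiN(SiMe3)2 (1.05 equiv), THF, −78 °C; cannulate into NBS (1.05 equiv), THF, −78 °C; AcOH quench
Reagents that add atoms: N-bromosuccinimide, BrN1C(=O)CCC1=O
Why: Electrophilic α-bromination of a lactone enolate, in which the pseudo-axial C4 aryl group shields one face of planar enolate 8 so that bromine enters anti to it and the new C3 stereocentre is set trans (3R) by substrate control, far faster at −78 °C than any bromination of the electron-rich arenes.

Step 5
Reactants: 9 (3R,4S)-3-bromo-6-chloro-4-(3,5-dimethoxyphenyl)-7-methoxychroman-2-one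
Product: 11 (2S,3S)-5-chloro-3-(3,5-dimethoxyphenyl)-6-methoxy-2,3-dihydrobenzofuran-2-carboxylic acid, via ring-opened bromo phenoxide carboxylate 10 (not isolated)
Conditions: LiOH·H2O (3 equiv), THF/H2O 3:1, −10 °C → 20 °C; then 1 M HCl to pH 2
Reagents that add atoms: lithium hydroxide, [Li+].[OH-]
Why: Hydroxide adds to the aryl-ester carbonyl of 9 and cleaves the lactone to the phenoxide α-bromo carboxylate 10, whose phenoxide oxygen then attacks the bromide-bearing carbon from the rear in an intramolecular SN2 reaction that forms O1–C2. The closest known reaction type is the Perkin coumarin-to-benzofuran ring contraction of 3-halocoumarins, run here on the saturated lactone as an intramolecular Williamson etherification. The dihydrofuran ring (O1, C2, C3, C3a, C7a) closes in the 5-exo-tet mode. The new C2 stereocentre is fixed by stereospecific inversion at the former lactone C3, so the trans (3R,4S) bromide should give the trans (2S,3S) acid while the aryl-bearing carbon is not touched. The step needs substitution to beat loss of HBr: in the lactone the C4 hydrogen is syn to bromine, so no anti-periplanar elimination is open before ring opening, the opening is run cold, and afterwards the carboxylate lowers the acidity of the α-hydrogen while the phenoxide is held five atoms from the electrophilic carbon.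

Step 6
Reactants: 11 (2S,3S)-5-chloro-3-(3,5-dimethoxyphenyl)-6-methoxy-2,3-dihydrobenzofuran-2-carboxylic acid; 12 4-iodo-1,2-dimethoxybenzene
Product: 13 (2S,3S)-5-chloro-2-(3,4-dimethoxyphenyl)-3-(3,5-dimethoxyphenyl)-6-methoxy-2,3-dihydrobenzofuran
Conditions: 12 (2 equiv), Ir[dF(CF3)ppy]2(dtbbpy)PF6 (1 mol%), NiCl2·glyme (10 mol%), dtbbpy (15 mol%), Cs2CO3 (1.5 equiv), DMF, blue LEDs (450 nm), 25 °C, degassed
Reagents that add atoms: none
Why: Nickel/photoredox decarboxylative arylation of an α-oxy acid, in which the excited iridium photocatalyst oxidises the caesium carboxylate, loss of CO2 gives the planar α-oxy C2 radical, and the aryl–nickel species from oxidative addition of zerovalent nickel into the C–I bond of 12 (much faster than into the ring A C–Cl bond) captures it and reductively eliminates on the face anti to the C3 aryl group, so the trans (2S) configuration is set by substrate control.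

Step 7
Reactants: 13 (2S,3S)-5-chloro-2-(3,4-dimethoxyphenyl)-3-(3,5-dimethoxyphenyl)-6-methoxy-2,3-dihydrobenzofuran; 14 3,5-dimethoxystyrene
Product: 15 (2S,3S)-2-(3,4-dimethoxyphenyl)-3-(3,5-dimethoxyphenyl)-5-[(E)-2-(3,5-dimethoxyphenyl)ethenyl]-6-methoxy-2,3-dihydrobenzofuran
Conditions: 14 (2 equiv), Pd2(dba)3 (2.5 mol%), [HP(t-Bu)3]BF4 (10 mol%), Cy2NMe (2 equiv), dioxane, 110 °C
Reagents that add atoms: none
Why: Mizoroki–Heck reaction, in which the bulky electron-rich P(t-Bu)3 lets zerovalent palladium insert into the deactivated aryl C–Cl bond, syn carbopalladation places the aryl group on the terminal carbon of 14 and syn β-hydride elimination gives the (E)-stilbene, the tertiary amine base leaving both stereocentres alone.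

Step 8
Reactants: 15 (2S,3S)-2-(3,4-dimethoxyphenyl)-3-(3,5-dimethoxyphenyl)-5-[(E)-2-(3,5-dimethoxyphenyl)ethenyl]-6-methoxy-2,3-dihydrobenzofuran
Product: 16 4-[(2S,3S)-3-(3,5-dihydroxyphenyl)-5-[(E)-2-(3,5-dihydroxyphenyl)ethenyl]-6-hydroxy-2,3-dihydrobenzofuran-2-yl]benzene-1,2-diol
Conditions: BBr3 (1 M in CH2Cl2, 14 equiv), CH2Cl2, −78 → 0 °C, then 20 °C, argon, dark; ice/H2O quench
Reagents that add atoms: none
Why: Lewis-acid cleavage of aryl methyl ethers, in which BBr3 coordinates each ether oxygen and bromide removes the methyl group by SN2 to leave aryloxyboron species that hydrolyse on work-up, the sp3 stereocentres taking no part and any reversible ionisation at C2 closing again to the favoured trans isomer.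

**Compound list**

1 | 4-chlororesorcinol (4-chlorobenzene-1,3-diol) | Oc1ccc(Cl)c(O)c1 | starting material
2 | malic acid (racemic 2-hydroxybutanedioic acid) | OC(=O)CC(O)C(=O)O | starting material
3 | formylacetic acid (3-oxopropanoic acid) | O=CCC(=O)O | intermediate
4 | 6-chloro-7-hydroxy-2H-chromen-2-one | O=C1C=Cc2cc(Cl)c(O)cc2O1 | intermediate
5 | 6-chloro-7-methoxy-2H-chromen-2-one | O=C1C=Cc2cc(Cl)c(OC)cc2O1 | intermediate
6 | 3,5-dimethoxyphenylboronic acid | COc1cc(OC)cc(B(O)O)c1 | starting material
7 | (S)-6-chloro-4-(3,5-dimethoxyphenyl)-7-methoxychroman-2-one | O=C1Oc2cc(OC)c(Cl)cc2[C@H](c2cc(OC)cc(OC)c2)C1 | intermediate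
8 | lithium (S)-6-chloro-4-(3,5-dimethoxyphenyl)-7-methoxy-4H-chromen-2-olate | [Li+].[O-]C1=C[C@@H](c2cc(OC)cc(OC)c2)c2cc(Cl)c(OC)cc2O1 | intermediate
9 | (3R,4S)-3-bromo-6-chloro-4-(3,5-dimethoxyphenyl)-7-methoxychroman-2-one | O=C1Oc2cc(OC)c(Cl)cc2[C@H](c2cc(OC)cc(OC)c2)[C@H]1Br | intermediate
10 | dilithium (2R,3S)-2-bromo-3-(5-chloro-4-methoxy-2-oxidophenyl)-3-(3,5-dimethoxyphenyl)propanoate | [Li+].[Li+].[O-]C(=O)[C@H](Br)[C@@H](c1cc(OC)cc(OC)c1)c1cc(Cl)c(OC)cc1[O-] | intermediate
11 | (2S,3S)-5-chloro-3-(3,5-dimethoxyphenyl)-6-methoxy-2,3-dihydrobenzofuran-2-carboxylic acid | Clc1cc2c(cc1OC)O[C@H](C(=O)O)[C@H]2c1cc(OC)cc(OC)c1 | intermediate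
12 | 4-iodo-1,2-dimethoxybenzene | COc1ccc(I)cc1OC | starting material
13 | (2S,3S)-5-chloro-2-(3,4-dimethoxyphenyl)-3-(3,5-dimethoxyphenyl)-6-methoxy-2,3-dihydrobenzofuran | Clc1cc2c(cc1OC)O[C@H](c1ccc(OC)c(OC)c1)[C@H]2c1cc(OC)cc(OC)c1 | intermediate
14 | 3,5-dimethoxystyrene | C=Cc1cc(OC)cc(OC)c1 | starting material
15 | (2S,3S)-2-(3,4-dimethoxyphenyl)-3-(3,5-dimethoxyphenyl)-5-[(E)-2-(3,5-dimethoxyphenyl)ethenyl]-6-methoxy-2,3-dihydrobenzofuran | COc1cc(OC)cc(/C=C/c2cc3c(cc2OC)O[C@H](c2ccc(OC)c(OC)c2)[C@H]3c2cc(OC)cc(OC)c2)c1 | intermediate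
16 | 4-[(2S,3S)-3-(3,5-dihydroxyphenyl)-5-[(E)-2-(3,5-dihydroxyphenyl)ethenyl]-6-hydroxy-2,3-dihydrobenzofuran-2-yl]benzene-1,2-diol | Oc1cc(O)cc(/C=C/c2cc3c(cc2O)O[C@H](c2ccc(O)c(O)c2)[C@H]3c2cc(O)cc(O)c2)c1 | target

**Step count and risks**

Total step count: 8. Longest linear sequence: 8 steps (1 → 16).

Steps most likely to fail:

Step 5. After the lactone opens, base-induced loss of HBr across the former C3–C4 bond, or sluggish displacement next to a carboxylate, may overtake the 5-exo-tet closure. The fallback makes the O1–C2 bond by a Mitsunobu etherification instead of a bromide displacement. It sets out from lactone 7: lithium enolate 8, generated as in step 4, is hydroxylated anti to the aryl group with 2-(phenylsulfonyl)-3-phenyloxaziridine (THF, −78 °C) to give (3R,4S)-6-chloro-4-(3,5-dimethoxyphenyl)-3-hydroxy-7-methoxychroman-2-one F1. Methanolysis (MeOH, cat. Et3N, 0 °C) should open it to methyl (2R,3S)-3-(5-chloro-2-hydroxy-4-methoxyphenyl)-3-(3,5-dimethoxyphenyl)-2-hydroxypropanoate F2. PPh3/DIAD (THF, 0 °C) should then activate the secondary alcohol, and the phenol closes the ring with inversion to methyl (2S,3S)-5-chloro-3-(3,5-dimethoxyphenyl)-6-methoxy-2,3-dihydrobenzofuran-2-carboxylate F3. Saponification (LiOH, THF/H2O, 0 °C) comes back to the route at acid 11.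

Step 6. The C2 radical may be intercepted poorly (slow oxidative addition of the electron-rich aryl iodide, hydrogen-atom capture leading to protodecarboxylation), or the facial selectivity may be incomplete. The fallback is a thermal decarboxylative Negishi arylation of a redox-active ester, in which the aryl–nickel species arises by transmetalation. It sets out from acid 11: DIC, N-hydroxyphthalimide and cat. DMAP (CH2Cl2, 20 °C) should give 1,3-dioxoisoindolin-2-yl (2S,3S)-5-chloro-3-(3,5-dimethoxyphenyl)-6-methoxy-2,3-dihydrobenzofuran-2-carboxylate F4. Iodide 12 is converted with zinc dust and LiCl (THF, 50 °C) into (3,4-dimethoxyphenyl)zinc iodide F5. NiCl2·glyme (20 mol%) and dtbbpy (40 mol%) in THF/DMF at 20 °C should couple F4 with F5, again anti to the C3 aryl group, and the route is rejoined at 13.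

Step 8. Lewis-acid ionisation of the C2–O1 bond and electrophilic attack on the electron-rich 2,4-dioxygenated stilbene may cause ring opening, oligomerisation or incomplete cleavage. The fallback removes the methyl ethers before the olefin exists and carries the phenols through the Heck reaction as silyl ethers. It sets out from chloride 13: BBr3 (CH2Cl2, −78 → 20 °C) should give 4-[(2S,3S)-5-chloro-3-(3,5-dihydroxyphenyl)-6-hydroxy-2,3-dihydrobenzofuran-2-yl]benzene-1,2-diol F6, and TBSCl/imidazole (DMF) its pentakis(tert-butyldimethylsilyl) ether F7. Commercial 3,5-dihydroxybenzaldehyde is silylated (TBSCl, imidazole, DMF) to 3,5-bis(tert-butyldimethylsilyloxy)benzaldehyde F8 and methylenated by a Wittig reaction (Ph3P=CH2, THF, 0 °C) to 3,5-bis(tert-butyldimethylsilyloxy)styrene F9. Heck coupling of F7 with F9 under the conditions of step 7 should give the heptakis(tert-butyldimethylsilyl) ether of the target F10, and Et3N·3HF (THF, 20 °C) releases target 16.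

Further compounds
F1 | step 5 | (3R,4S)-6-chloro-4-(3,5-dimethoxyphenyl)-3-hydroxy-7-methoxychroman-2-one | O=C1Oc2cc(OC)c(Cl)cc2[C@H](c2cc(OC)cc(OC)c2)[C@H]1O
F2 | step 5 | methyl (2R,3S)-3-(5-chloro-2-hydroxy-4-methoxyphenyl)-3-(3,5-dimethoxyphenyl)-2-hydroxypropanoate | COC(=O)[C@H](O)[C@@H](c1cc(OC)cc(OC)c1)c1cc(Cl)c(OC)cc1O
F3 | step 5 | methyl (2S,3S)-5-chloro-3-(3,5-dimethoxyphenyl)-6-methoxy-2,3-dihydrobenzofuran-2-carboxylate | Clc1cc2c(cc1OC)O[C@H](C(=O)OC)[C@H]2c1cc(OC)cc(OC)c1
F4 | step 6 | 1,3-dioxoisoindolin-2-yl (2S,3S)-5-chloro-3-(3,5-dimethoxyphenyl)-6-methoxy-2,3-dihydrobenzofuran-2-carboxylate | Clc1cc2c(cc1OC)O[C@H](C(=O)ON1C(=O)c3ccccc3C1=O)[C@H]2c1cc(OC)cc(OC)c1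
F5 | step 6 | (3,4-dimethoxyphenyl)zinc iodide | COc1ccc([Zn]I)cc1OC
F6 | step 8 | 4-[(2S,3S)-5-chloro-3-(3,5-dihydroxyphenyl)-6-hydroxy-2,3-dihydrobenzofuran-2-yl]benzene-1,2-diol | Clc1cc2c(cc1O)O[C@H](c1ccc(O)c(O)c1)[C@H]2c1cc(O)cc(O)c1
F7 | step 8 | (2S,3S)-2-[3,4-bis(tert-butyldimethylsilyloxy)phenyl]-3-[3,5-bis(tert-butyldimethylsilyloxy)phenyl]-6-(tert-butyldimethylsilyloxy)-5-chloro-2,3-dihydrobenzofuran | Clc1cc2c(cc1O[Si](C)(C)C(C)(C)C)O[C@H](c1ccc(O[Si](C)(C)C(C)(C)C)c(O[Si](C)(C)C(C)(C)C)c1)[C@H]2c1cc(O[Si](C)(C)C(C)(C)C)cc(O[Si](C)(C)C(C)(C)C)c1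
F8 | step 8 | 3,5-bis(tert-butyldimethylsilyloxy)benzaldehyde | O=Cc1cc(O[Si](C)(C)C(C)(C)C)cc(O[Si](C)(C)C(C)(C)C)c1
F9 | step 8 | 3,5-bis(tert-butyldimethylsilyloxy)styrene | C=Cc1cc(O[Si](C)(C)C(C)(C)C)cc(O[Si](C)(C)C(C)(C)C)c1
F10 | step 8 | (2S,3S)-2-[3,4-bis(tert-butyldimethylsilyloxy)phenyl]-3-[3,5-bis(tert-butyldimethylsilyloxy)phenyl]-5-[(E)-2-[3,5-bis(tert-butyldimethylsilyloxy)phenyl]ethenyl]-6-(tert-butyldimethylsilyloxy)-2,3-dihydrobenzofuran | CC(C)(C)[Si](C)(C)Oc1cc(O[Si](C)(C)C(C)(C)C)cc(/C=C/c2cc3c(cc2O[Si](C)(C)C(C)(C)C)O[C@H](c2ccc(O[Si](C)(C)C(C)(C)C)c(O[Si](C)(C)C(C)(C)C)c2)[C@H]3c2cc(O[Si](C)(C)C(C)(C)C)cc(O[Si](C)(C)C(C)(C)C)c2)c1
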